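**Plan**
- Retrosynthesis: the four benzyl ethers come off last. The two CH2OAc groups go back to a cis-fused γ-lactone (C3 carbonyl carbon, C4 CH2O). The tetrahydrofuran is then cut at C3–C4 and O1–C5.
- The cut gives an aroylacetate (C2, C3, O1 as ketone oxygen, ester carbon as the future C3 CH2OAc) and a cinnamyl acetate (C4, C5, CH2OAc). Both are C6–C3 units, from 3',4'-dihydroxyacetophenone plus dimethyl carbonate and from caffeic acid.
- Enabling feature: the ring O1–C2–C3–C4–C5 carries electron-rich aryl groups on C2 and C5, so O1/C2/C3 is a masked 1,3-dicarbonyl and C5 is a benzylic carbon able to carry radical and cation.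
- Forward: the two halves are made separately and joined in one manganese(III) annulation that closes the only ring. Reduction, lactonisation, LiAlH4, acetylation, acid equilibration and hydrogenolysis follow.
- Stereochemistry: C4/C5 trans from the ring closure; C3 cis to C4 through the lactone funnel; C2 by acid equilibration to the isomer with each aryl trans to its neighbour.

Key step: step 6

Remark on the chemistry: the SMILES describes the meso (2R,3S,4R,5S) isomer (aryl groups cis to each other, acetoxymethyl groups cis to each other, each aryl trans to the adjacent acetoxymethyl). The target is therefore achiral, racemic intermediates suffice and no enantiocontrol is planned. Ring numbering O1, C2–C5 of the tetrahydrofuran is used throughout.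

**Step 1**
Reactants: 1 1-(3,4-dihydroxyphenyl)ethanone
Product: 2 1-[3,4-bis(benzyloxy)phenyl]ethanone
Conditions: BnBr (2.4 equiv), K2CO3, DMF, 60 °C
Reagents that add atoms: benzyl bromide, BrCc1ccccc1
Why: Williamson ether synthesis on the two phenoxides should proceed cleanly, the methyl ketone being inert to carbonate.

**Step 2**
Reactants: 2 1-[3,4-bis(benzyloxy)phenyl]ethanone; 3 dimethyl carbonate
Product: 4 methyl 3-[3,4-bis(benzyloxy)phenyl]-3-oxopropanoate
Conditions: NaH (2.5 equiv), (MeO)2CO (3 equiv), THF, reflux; then aq. HCl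
Reagents that add atoms: none
Why: Crossed Claisen condensation of the ketone enolate with dimethyl carbonate is driven to completion by deprotonation of the β-keto ester formed.

**Step 3**
Reactants: 5 caffeic acid
Product: 6 benzyl (E)-3-[3,4-bis(benzyloxy)phenyl]acrylate
Conditions: BnBr (3.5 equiv), K2CO3, DMF, 60 °C, N2
Reagents that add atoms: benzyl bromide, BrCc1ccccc1
Why: Williamson etherification of both phenols together with O-alkylation of the carboxylate should give the tribenzyl compound in one operation, with the E-alkene untouched.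

**Step 4**
Reactants: 6 benzyl (E)-3-[3,4-bis(benzyloxy)phenyl]acrylate
Product: 7 (E)-3-[3,4-bis(benzyloxy)phenyl]prop-2-en-1-ol
Conditions: DIBAL-H (2.5 equiv), CH2Cl2, −78 → 0 °C; Rochelle salt
Reagents that add atoms: none
Why: DIBAL-H 1,2-reduction of a cinnamate ester should give the allylic alcohol without conjugate reduction and without touching the aryl benzyl ethers.

**Step 5**
Reactants: 7 (E)-3-[3,4-bis(benzyloxy)phenyl]prop-2-en-1-ol
Product: 8 (E)-3-[3,4-bis(benzyloxy)phenyl]allyl acetate
Conditions: Ac2O, pyridine, DMAP (cat.), CH2Cl2, rt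
Reagents that add atoms: acetic anhydride, CC(=O)OC(C)=O
Why: DMAP-catalysed acylation of a primary allylic alcohol is routine and leaves the alkene geometry unchanged.

**Step 6**
Reactants: 4 methyl 3-[3,4-bis(benzyloxy)phenyl]-3-oxopropanoate; 8 (E)-3-[3,4-bis(benzyloxy)phenyl]allyl acetate
Product: 9 rac-methyl trans-4-(acetoxymethyl)-2,5-bis[3,4-bis(benzyloxy)phenyl]-4,5-dihydrofuran-3-carboxylate
Conditions: Mn(OAc)3·2H2O (2.2 equiv), AcOH, 70 °C, N2
Reagents that add atoms: none
Why: Manganese(III) converts the enolate of 4 into an electrophilic α-radical that adds to the alkene carbon of 8 carrying CH2OAc (C3–C4 bond); a second manganese(III) oxidises the resulting benzylic radical to the cation, which the ketone enol oxygen captures (O1–C5 bond) in a radical–polar crossover. The closest known reaction is the manganese(III) acetate oxidative (3+2) annulation of 1,3-dicarbonyl compounds with styrenes to 4,5-dihydrofurans. The single ring closes by five-membered O-alkylation of the enol on the benzylic cation, an enolendo closure with C2=C3 inside the new ring. C4 and C5 are created together and should come out trans because the planar cation closes with its aryl group anti to the neighbouring acetoxymethyl group, and reversible C5–O ionisation in hot acetic acid leads to the same isomer; the product is racemic, which is sufficient for a meso target. The step needs attack of the radical at the alkene carbon remote from the aryl group and capture of the cation by the enol oxygen in preference to acetic acid; the 3,4-bis(benzyloxy)phenyl group secures the first by stabilising radical and cation at C5, and the intramolecular five-ring closure secures the second.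

**Step 7**
Reactants: 9 rac-methyl trans-4-(acetoxymethyl)-2,5-bis[3,4-bis(benzyloxy)phenyl]-4,5-dihydrofuran-3-carboxylate
Product: 11 methyl 4-(hydroxymethyl)-2,5-bis[3,4-bis(benzyloxy)phenyl]tetrahydrofuran-3-carboxylate (4,5-trans; mixture of C2 and C3 epimers), via tetrahydrofuran acetate ester 10 (not isolated)
Conditions: Mg turnings (10 equiv), MeOH–THF, 0 °C → rt; sat. aq. NH4Cl
Reagents that add atoms: none
Why: Magnesium in methanol is a single-electron conjugate reduction of β-aryl acrylates that is established for the β-aryl-β-oxy acrylate of 2-arylbenzofuran-3-carboxylates, and the magnesium methoxide formed should methanolyse the acetate; C2 and C3 are not controlled here and are corrected in steps 8 and 11.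

**Step 8**
Reactants: 11 methyl 4-(hydroxymethyl)-2,5-bis[3,4-bis(benzyloxy)phenyl]tetrahydrofuran-3-carboxylate
Product: 12 cis-fused γ-lactone bridging C3 (carbonyl) and C4 (CH2O) of 2,5-bis[3,4-bis(benzyloxy)phenyl]tetrahydrofuran, i.e. 4,6-bis[3,4-bis(benzyloxy)phenyl]tetrahydro-1H,3H-furo[3,4-c]furan-1-one (C5 aryl trans to the C4 CH2; mixture of C2 epimers)
Conditions: t-BuOK (0.3 equiv), THF, 0 °C → rt; AcOH
Reagents that add atoms: none
Why: In this base-mediated epimerisation–lactonisation (intramolecular transesterification) only the isomer with the C3 ester cis to the C4 hydroxymethyl can close the fused five-membered lactone, while the ester enolate interconverts the C3 epimers, so the mixture should funnel to C3 cis to C4.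

**Step 9**
Reactants: 12 the cis-fused lactone
Product: 13 [2,5-bis[3,4-bis(benzyloxy)phenyl]tetrahydrofuran-3,4-diyl]dimethanol (3,4-cis, 4,5-trans; mixture of C2 epimers)
Conditions: LiAlH4, THF, 0 °C → rt; Fieser work-up
Reagents that add atoms: none
Why: Lithium aluminium hydride reduction of a γ-lactone to the 1,4-diol is reliable and fixes the cis relation of the two hydroxymethyl groups, since C3 is no longer epimerisable.

**Step 10**
Reactants: 13 the cis-diol
Product: 14 [2,5-bis[3,4-bis(benzyloxy)phenyl]tetrahydrofuran-3,4-diyl]bis(methylene) diacetate (3,4-cis, 4,5-trans; mixture of C2 epimers)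
Conditions: Ac2O, pyridine, DMAP (cat.), CH2Cl2, rt
Reagents that add atoms: acetic anhydride, CC(=O)OC(C)=O
Why: DMAP-catalysed acylation of two primary alcohols is routine and caps the hydroxyl groups so they cannot trap a benzylic cation in the next step.

**Step 11**
Reactants: 14 the diacetate as C2 epimer mixture
Product: 15 meso-(2R,3S,4R,5S)-[2,5-bis[3,4-bis(benzyloxy)phenyl]tetrahydrofuran-3,4-diyl]bis(methylene) diacetate (2,3-trans, 3,4-cis, 4,5-trans)
Conditions: BF3·OEt2 (0.5 equiv), CH2Cl2, −20 → 0 °C; sat. aq. NaHCO3
Reagents that add atoms: none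
Why: Lewis acid-mediated benzylic epimerisation, known for 2,5-diaryltetrahydrofuran lignans, reversibly ionises the para-alkoxybenzylic C–O bonds, so C2 (and C5) should settle in the thermodynamically preferred arrangement with each aryl trans to its neighbouring acetoxymethyl group.

**Step 12**
Reactants: 15 the meso tetrabenzyl diacetate
Product: 16 meso-(2R,3S,4R,5S)-[2,5-bis(3,4-dihydroxyphenyl)tetrahydrofuran-3,4-diyl]bis(methylene) diacetate (target)
Conditions: H2 (1 atm), 10% Pd/C, EtOAc–THF, rt
Reagents that add atoms: none
Why: Catalytic hydrogenolysis of aryl benzyl ethers at atmospheric pressure in a non-alcoholic solvent should free the catechols while leaving the acetates, the ring ether and all four stereocentres untouched.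

**Compound list**
1 | 1-(3,4-dihydroxyphenyl)ethanone | CC(=O)c1ccc(O)c(O)c1 | starting material
2 | 1-[3,4-bis(benzyloxy)phenyl]ethanone | CC(=O)c1ccc(OCc2ccccc2)c(OCc2ccccc2)c1 | intermediate
3 | dimethyl carbonate | COC(=O)OC | starting material
4 | methyl 3-[3,4-bis(benzyloxy)phenyl]-3-oxopropanoate | COC(=O)CC(=O)c1ccc(OCc2ccccc2)c(OCc2ccccc2)c1 | intermediate
5 | caffeic acid | OC(=O)/C=C/c1ccc(O)c(O)c1 | starting material
6 | benzyl (E)-3-[3,4-bis(benzyloxy)phenyl]acrylate | O=C(OCc1ccccc1)/C=C/c1ccc(OCc2ccccc2)c(OCc2ccccc2)c1 | intermediate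
7 | (E)-3-[3,4-bis(benzyloxy)phenyl]prop-2-en-1-ol | OC/C=C/c1ccc(OCc2ccccc2)c(OCc2ccccc2)c1 | intermediate
8 | (E)-3-[3,4-bis(benzyloxy)phenyl]allyl acetate | CC(=O)OC/C=C/c1ccc(OCc2ccccc2)c(OCc2ccccc2)c1 | intermediate
9 | rac-methyl trans-4-(acetoxymethyl)-2,5-bis[3,4-bis(benzyloxy)phenyl]-4,5-dihydrofuran-3-carboxylate | COC(=O)C1=C(c2ccc(OCc3ccccc3)c(OCc3ccccc3)c2)O[C@H](c2ccc(OCc3ccccc3)c(OCc3ccccc3)c2)[C@H]1COC(C)=O | intermediate
10 | methyl 4-(acetoxymethyl)-2,5-bis[3,4-bis(benzyloxy)phenyl]tetrahydrofuran-3-carboxylate, 4,5-trans, C2 and C3 left undefined (epimer mixture, not isolated) | COC(=O)C1C(c2ccc(OCc3ccccc3)c(OCc3ccccc3)c2)O[C@H](c2ccc(OCc3ccccc3)c(OCc3ccccc3)c2)[C@H]1COC(C)=O | intermediate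
11 | methyl 4-(hydroxymethyl)-2,5-bis[3,4-bis(benzyloxy)phenyl]tetrahydrofuran-3-carboxylate, 4,5-trans, C2 and C3 left undefined (epimer mixture) | COC(=O)C1C(c2ccc(OCc3ccccc3)c(OCc3ccccc3)c2)O[C@H](c2ccc(OCc3ccccc3)c(OCc3ccccc3)c2)[C@H]1CO | intermediate
12 | cis-fused 4,6-bis[3,4-bis(benzyloxy)phenyl]tetrahydro-1H,3H-furo[3,4-c]furan-1-one, 4-aryl trans to the C3a CH2, aryl-bearing C6 (old C2) left undefined (epimer mixture) | O=C1OC[C@H]2[C@@H]1C(c1ccc(OCc3ccccc3)c(OCc3ccccc3)c1)O[C@@H]2c1ccc(OCc2ccccc2)c(OCc2ccccc2)c1 | intermediate
13 | [2,5-bis[3,4-bis(benzyloxy)phenyl]tetrahydrofuran-3,4-diyl]dimethanol, 3,4-cis, 4,5-trans, C2 left undefined (epimer mixture) | OC[C@@H]1[C@H](CO)[C@@H](c2ccc(OCc3ccccc3)c(OCc3ccccc3)c2)OC1c1ccc(OCc2ccccc2)c(OCc2ccccc2)c1 | intermediate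
14 | [2,5-bis[3,4-bis(benzyloxy)phenyl]tetrahydrofuran-3,4-diyl]bis(methylene) diacetate, 3,4-cis, 4,5-trans, C2 left undefined (epimer mixture) | CC(=O)OC[C@@H]1[C@H](COC(C)=O)[C@@H](c2ccc(OCc3ccccc3)c(OCc3ccccc3)c2)OC1c1ccc(OCc2ccccc2)c(OCc2ccccc2)c1 | intermediate
15 | meso-(2R,3S,4R,5S)-[2,5-bis[3,4-bis(benzyloxy)phenyl]tetrahydrofuran-3,4-diyl]bis(methylene) diacetate | CC(=O)OC[C@@H]1[C@H](COC(C)=O)[C@@H](c2ccc(OCc3ccccc3)c(OCc3ccccc3)c2)O[C@H]1c1ccc(OCc2ccccc2)c(OCc2ccccc2)c1 | intermediate
16 | meso-(2R,3S,4R,5S)-[2,5-bis(3,4-dihydroxyphenyl)tetrahydrofuran-3,4-diyl]bis(methylene) diacetate | CC(=O)OC[C@@H]1[C@H](COC(C)=O)[C@@H](c2ccc(O)c(O)c2)O[C@H]1c1ccc(O)c(O)c1 | target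

**Step count**
Total: 12 steps. Longest linear sequence: 10 steps (steps 3–12, from caffeic acid).

**Steps most likely to fail**

Step 6. The electron-rich styrene and arenes may be oxidised or oligomerised by manganese(III), and the benzylic cation may be intercepted by acetic acid instead of the enol oxygen, so conversion to the dihydrofuran may be poor. The fallback generates the same radical without a stoichiometric oxidant. It sets out from 4, which is brominated with NBS (cat. NH4OAc, Et2O, rt) to methyl 2-bromo-3-[3,4-bis(benzyloxy)phenyl]-3-oxopropanoate F1. F1 and 8 are then combined under visible-light photoredox catalysis (fac-Ir(ppy)3, NaHCO3, MeCN, blue LEDs): reductive C–Br cleavage gives the α-radical, which adds to the alkene; the benzylic radical is oxidised by the catalyst and the cation closes on the enol oxygen. The same two bonds form and the sequence comes back to the route at 9.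

Step 7. The radical anion may fragment at the benzylic C5–O1 bond, or the magnesium ester enolate may expel the ring oxygen, so the ring may open instead of the alkene being saturated. The fallback replaces electron transfer by surface hydrogenation. It sets out from 9, which is hydrogenated over 5% Rh/Al2O3 (H2, 3–4 atm, EtOAc), a catalyst that should spare the benzyl ethers. Syn addition should give methyl 2,3-cis-4-(acetoxymethyl)-2,5-bis[3,4-bis(benzyloxy)phenyl]tetrahydrofuran-3-carboxylate F2, drawn for delivery anti to the acetoxymethyl group; the facial outcome is immaterial because C3 and C2 are corrected in steps 8 and 11. K2CO3 in MeOH then removes the acetate and the sequence comes back to the route at 11.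

Step 11. The thermodynamic bias at C2 may be incomplete, and the ring-opened benzylic cation may be captured irreversibly by the other dialkoxyaryl ring (Friedel–Crafts closure to an aryltetralin) or diverted by acetate participation.

**Further compounds**
F1 | step 6 | methyl 2-bromo-3-[3,4-bis(benzyloxy)phenyl]-3-oxopropanoate | COC(=O)C(Br)C(=O)c1ccc(OCc2ccccc2)c(OCc2ccccc2)c1
F2 | step 7 | rac-methyl 4-(acetoxymethyl)-2,5-bis[3,4-bis(benzyloxy)phenyl]tetrahydrofuran-3-carboxylate, 2,3-cis, 3,4-cis, 4,5-trans | COC(=O)[C@@H]1[C@H](COC(C)=O)[C@@H](c2ccc(OCc3ccccc3)c(OCc3ccccc3)c2)O[C@@H]1c1ccc(OCc2ccccc2)c(OCc2ccccc2)c1
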